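## Structural features

The target contains two oxazoles. Ring B is a 5-monosubstituted oxazole whose C5 is joined through one methylene to C2 of ring A, a 2,4-disubstituted oxazole, and C4 of ring A carries a six-carbon chain C1'–C6'. Along the chain, C1' is a secondary carbinol (R), C2' is a methylene, C3' (S) bears the tetradecanoate, C4' (R) and C5' (S) are free secondary carbinols and C6' is a methyl group. C3', C4' and C5' are contiguous (C3'/C4' anti, C4'/C5' syn in the zigzag drawing); C1' is separated from them by C2' and is 1,3-syn to C3'. The fragile points are the secondary ester, which has a free hydroxyl 1,2 to it (C4') and two more 1,3 to it (C1', C5') and can migrate under base or strong acid, the acidic methylene between the two azoles, the free C2–H of ring B, and the carbinol C1' next to ring A. The real difficulty lies in the chain, not the heteroaromatic part: four hydroxyls must be told apart so that only O3' is acylated, and four stereocentres must be set, one of them remote. The key step exploits the fact that C1'–C5' with C3'(S) and C4'(R) is the carbon chain of 2-deoxy-D-ribose with both of its stereocentres (a CIP analysis of both structures confirms the match). With O4' as an ether next to a C5' aldehyde, a magnesium chelate between these two oxygens lets the missing C6' methyl enter from one face and creates C5' syn to O4'.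

## Logic of the disconnections

**29 from 28.** Only acetal C–O bonds are broken in the last step: the mixed acetal on O1' and the cyclic arylidene acetal on O4'/O5'. The cut is placed there so that every hydroxyl except O3' is masked by groups that leave in one mild acidic treatment, and the ester never meets base or fluoride. The gain is a precursor with no free hydroxyl next to the ester. The forward step needs an acid weak enough that the acyl group stays on O3'.

**28 from 26 and 27.** The O3'–acyl bond is cut. The ester goes on late because it would not survive the base-mediated C–C bond formation at C1'. The gain is that the C14 chain leaves as 27 and 26 holds a single free hydroxyl. The forward step must find O3' as the only nucleophile.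

**26 from 25.** The O3'–Si bond is cut. The silyl ether is the one group on the chain that fluoride removes, so it is the handle for O3'. This demands that O1', O4' and O5' carry fluoride-stable acetals in 25.

**25 from 23 (through 24), 23 from 22, 22 from 21, 21 from 20.** Ring A is opened at O1–C5 and its C4=C5 unsaturation is removed, which leads to the α-amido aldehyde 23 and, one oxidation level down, to alcohol 22. An oxazole with an unactivated alkyl group on C4 is best closed from an acyclic amide onto a carbonyl carbon that becomes C5. The gain is that ring A becomes the amide of a 2-amino-1,3-diol. The forward sequence needs O1' blocked and the primary oxygen free, hence protection at O1' (21) and then selective desilylation (22).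

**20 from 18 and 19.** The amide C–N bond is cut. Ring B and its methylene arrive intact in 19, so no chemistry is done on the sensitive 5-monosubstituted oxazole. The forward step must acylate nitrogen in the presence of a free secondary hydroxyl.

**18 from 17, 17 from 14 and 16.** The amine is traced to a nitro group, and the bond between the nitro-bearing carbon (future C4 of ring A) and C1' is cut. This is the one C–C bond that joins the heteroaromatic half to the sugar-derived chain, and it gives an aldehyde, 14, and a two-carbon nitro compound, 16. The forward addition must set C1' although the nearest stereocentre, C3', is two atoms away and carries a non-directing silyl ether, so a chiral catalyst has to choose the face.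

**16 from 15.** The O–Si bond is cut. The silyl group keeps the nitro alcohol from dehydrating and later lets the primary oxygen be freed selectively.

**14 from 13, 13 from 12.** The aldehyde is traced to the dithiane (two C–S bonds), and the arylidene acetal to a PMB ether on O4' with a free O5' (one acetal C–O bond). The gain is that 12 is exactly the product of the methyl addition and its PMB group is reused as the O4'/O5' protecting group. The forward step needs an oxidant that attacks the electron-rich benzyl ether and not the dithiane, under anhydrous conditions.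

**12 from 10 and 11.** The C5'–C6' bond is cut, which removes the methyl group and the C5' stereocentre together. After this cut, 10 has only the two stereocentres that 1 supplies. The forward addition must be syn to O4', which needs a chelating ether on O4' and a non-chelating group on O3'; this fixes the protecting group pattern of 10.

**10 from 9, 9 from 8, 8 from 6 and 7.** The oxidation level at C5' is adjusted; the PMB ether on O4' with free O5' is traced to a cyclic arylidene acetal (one acetal C–O bond, broken by hydride in the forward sense), and this to diol 6 and 7. The two hydroxyls of a terminal 1,2-diol are thus told apart without separate protection and deprotection. The forward step needs reductive opening towards the secondary ether.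

**6 from 5, 5 from 4, 4 from 3, 3 from 1 and 2.** The O3' silyl ether, a temporary acetonide and the two C–S bonds of the dithioacetal are removed in turn. The acetonide detour is taken because only a ketal closes with certainty on O4'/O5' of 3. An arylidene acetal put directly on 3 could close the six-membered ring on O3'/O5', in which the aryl group, the C2' substituent and O4'H are all equatorial. The forward sequence needs acetonide hydrolysis that spares the silyl ether and the dithiane.

## Other disconnections considered

**Alternative 1:** The cut is the O1–C5 bond of ring A together with its C4=C5 double bond, leading to the hydroxy amide A2.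
- **Forward key step:** the primary alcohol of A2 is oxidised with Dess–Martin periodinane, and PPh3, I2 and Et3N close the amide oxygen onto the new aldehyde carbon and aromatise to the bis-oxazole A1.
- **In its favour:** the heteroaromatic ring is made late from a robust amide. The protecting groups of A1 (silyl on O1', PMB on O3', acetonide on O4'/O5') are mutually orthogonal and free of stereorandom acetal carbons. On this point the alternative is the better plan, since the chosen route carries two epimeric acetal centres from step 15 on.
- **Against it here:** as the strategy-bearing step it forms no chain C–C bond and no stereocentre, so all four stereocentres of A2 must come from elsewhere. A PMB group on O3' cannot come from a chelation-controlled methyl addition, which wants the ether on O4', so the C3'–C5' triad needs another source. The acetonide needs stronger acid at the end, with the ester already next to it.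
- **Comparison:** on structure, the alternative addresses ring A and the chosen plan addresses the chain. On mechanism, it is the same 5-exo closure and elimination used in step 18, so the two are equal. On step economy, ring A costs the same number of operations in both.

**Alternative 2:** The cut removes the O3'–acyl bond and the C5'–H bond together, leading to the β-hydroxy ketone A4 and tetradecanal A5.
- **Forward key step:** the C3' hydroxyl adds to A5 and, with SmI2 (divalent samarium) as precatalyst, the hemiacetal hydrogen is passed to the C5' ketone through a six-membered chair-like chelate (Evans–Tishchenko reduction). This gives A3, with the ester on O3' and the C5' carbinol 1,3-anti to it.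
- **In its favour:** the ester and C5' are made in one operation and the mechanism itself delivers the acyl group to O3', so no hydroxyl has to be singled out for acylation. On the end game this is better in step economy than the chosen plan, which needs steps 19 and 20 and an acid hydrolysis beside the ester.
- **Against it here:** A4 must already contain ring A, C1' and the anti C3'/C4' pair, with C4' next to a ketone and therefore epimerisable. C3'/C4' would have to be built by an anti-selective glycolate-type aldol instead of being bought. Two basic oxazole nitrogens may hold the oxophilic catalyst. A3 also has a free O5' 1,3 to the new ester under Lewis acidic conditions.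
- **Comparison:** on structure, it uses the 1,3-relationship C3'/C5' (anti) where the chosen plan uses the 1,2-relationship C4'/C5' (syn); both fit the target. On mechanism, it is an intramolecular hydride delivery against an intermolecular chelate-controlled carbanion addition; both rest on a metal bridging two oxygens and are equal in predictability. On step economy, the alternative is shorter after its key step and longer before it, because no chiral-pool compound supplies A4.

**Alternative 3:** The cut is the bond between the future C4 of ring A and C1', leading to aldehyde A7 and the nitro compound 16.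
- **Forward key step:** Cu(OAc)2 with a chiral bis(oxazoline) forms the nitronate of 16, which adds to A7 and gives A6 with the C1' carbinol (epimers at the nitro carbon).
- **In its favour:** it joins the two halves under nearly neutral conditions. It is the same bond and reaction type as step 12 of the chosen route, so on this bond the two plans are equal. A7 carries PMB on O3' and an acetonide, which gives single diastereomers and lets O3' be freed cleanly by oxidation; on protecting-group clarity the alternative is the better plan.
- **Against it here:** A7 is an L-configured 2,6-dideoxyhexose derivative and not a cheap pool compound, so the C5' methyl carbinol would still have to be made, most plausibly by the addition of step 8. The chelating ether β to the aldehyde may impose its own 1,3-bias, which the catalyst must match or override.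
- **Comparison:** on structure, it addresses the remote C1', while the chosen key step addresses C5' and so supplies the triad. On mechanism, it is catalyst control on an unbranched aldehyde against substrate control through a rigid five-membered chelate; the chelate is the more predictable. On step economy, the count after A6 equals that after 17; before it, the alternative is shorter only if A7 is available in fewer than the ten steps that lead to 14.

Key step: step 8

Remarks on the chemistry (assumptions):
- The chain numbering C1' (dithiane carbon, later the carbinol on ring A) to C6' (methyl) is used for all intermediates.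
- The arylidene acetal carbon, the THP acetal carbon and the nitro- or amide-bearing carbon are carried as epimer mixtures, since all three centres disappear before the target.
- In step 12 the ligand enantiomer (both are available) is taken to be the one that directs the nitronate to the Si face of the aldehyde of 14; the sense of induction for this substrate is not predicted here.
- TBDPS = tert-butyldiphenylsilyl, TBS = tert-butyldimethylsilyl, PMB = 4-methoxybenzyl, THP = oxan-2-yl.

## Route

Step 1
Reactants: 1 2-deoxy-D-ribose; 2 propane-1,3-dithiol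
Product: 3 2-deoxy-D-ribose propane-1,3-diyl dithioacetal, (2R,3S)-4-(1,3-dithian-2-yl)butane-1,2,3-triol
Conditions: conc. HCl (aq), 0 °C → rt
Reagents that add atoms: none
Why: Acid-catalysed dithioacetalisation traps the open-chain aldehyde, so the pyranose opens and C1' is stored as a 1,3-dithiane that later resists hydride, Grignard reagent and fluoride. C3' and C4' are not involved and keep the configuration of the sugar.

Step 2
Reactants: 3 dithiane triol
Product: 4 4',5'-O-isopropylidene dithiane alcohol (O3' free)
Conditions: 2,2-dimethoxypropane, TsOH·H2O (cat.), acetone, rt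
Reagents that add atoms: 2,2-dimethoxypropane, COC(C)(C)OC
Why: Acetonide formation under thermodynamic control; the terminal dioxolane is favoured over the 3',5'-dioxane (axial methyl) and over the cis-disubstituted 3',4'-dioxolane, so only O3' stays free. A direct arylidene acetal on 3 is avoided because the all-equatorial 3',5'-dioxane would compete.

Step 3
Reactants: 4 acetonide alcohol
Product: 5 O3'-TBDPS 4',5'-acetonide
Conditions: TBDPSCl, imidazole, DMAP (cat.), DMF, rt → 40 °C
Reagents that add atoms: tert-butyl(chloro)diphenylsilane, CC(C)(C)[Si](Cl)(c1ccccc1)c1ccccc1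
Why: Imidazole-mediated silylation of the only free hydroxyl. The bulky, weakly basic TBDPS ether is preferred to TBS because it does not chelate magnesium in step 8 and outlasts the acid of step 4 and the HF·pyridine of step 16.

Step 4
Reactants: 5 O3'-TBDPS 4',5'-acetonide
Product: 6 O3'-TBDPS 4',5'-diol
Conditions: AcOH/H2O (4:1), 40 °C
Reagents that add atoms: none
Why: Mild acid hydrolysis of the terminal isopropylidene acetal; the TBDPS ether and the dithiane are stable to aqueous acetic acid, and silyl migration is not expected under acid.

Step 5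
Reactants: 6 O3'-TBDPS 4',5'-diol; 7 4-methoxybenzaldehyde dimethyl acetal
Product: 8 O3'-TBDPS 4',5'-O-(4-methoxybenzylidene) acetal
Conditions: PPTS (cat.), CH2Cl2, rt
Reagents that add atoms: none
Why: Acid-catalysed transacetalisation; with O3' blocked only the 4',5'-diol can react, so the regiochemistry is unambiguous. The acetal carbon forms as two epimers, which is of no consequence.

Step 6
Reactants: 8 4',5'-O-(4-methoxybenzylidene) acetal
Product: 9 O3'-TBDPS O4'-PMB primary alcohol
Conditions: iBu2AlH (3 equiv), CH2Cl2, −78 → 0 °C; aq. potassium sodium tartrate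
Reagents that add atoms: none
Why: Reductive opening of the arylidene acetal; aluminium binds the less hindered primary oxygen, the C–O5' bond breaks and hydride reduces the oxocarbenium ion, which leaves PMB on the secondary O4' and frees the primary alcohol.

Step 7
Reactants: 9 O4'-PMB primary alcohol
Product: 10 C5' aldehyde (C1' dithiane, O3'-TBDPS, O4'-PMB)
Conditions: SO3·pyridine, DMSO, i-Pr2NEt, CH2Cl2, 0 °C
Reagents that add atoms: none
Why: Parikh–Doering oxidation of the primary alcohol; the cold, non-acidic conditions limit epimerisation at C4' and, unlike hypervalent iodine oxidants, leave the dithiane alone. The aldehyde is used without storage.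

Step 8
Reactants: 10 C5' aldehyde; 11 methylmagnesium bromide
Product: 12 C5' methyl carbinol (2-deoxy-L-fucose 1,3-dithiane, O3'-TBDPS, O4'-PMB, free O5')
Conditions: MgBr2·OEt2 (3 equiv), CH2Cl2, −78 °C; then MeMgBr (3 M in Et2O), −78 °C; aq. NH4Cl
Reagents that add atoms: none
Why: MgBr2·OEt2 is added first so that divalent magnesium closes a five-membered chelate between the aldehyde oxygen and the O4' ether oxygen of 10 (Cram cyclic model), which locks the C4'–C5' rotamer with C=O and C4'–O syn-periplanar. The methyl group of 11 then adds to the carbonyl carbon from the chelate face that carries only the C4' hydrogen, opposite the C3' chain, and this forms the C5'–C6' bond. The closest known reaction type is the chelation-controlled Grignard addition to α-alkoxy aldehydes, which gives syn-1,2-diol derivatives. No ring is closed; the chelate is only a transient magnesium complex. The one new stereocentre, C5', is controlled by the existing C4' stereocentre through that chelate (1,2-induction), and the expected result is the syn (threo) C4'/C5' pair, S at C5'. The step needs syn over the Felkin–Anh anti product: the unhindered, Lewis basic PMB ether secures the α-chelate, the bulky and weakly basic silyl ether on O3' cannot form a competing six-membered β-chelate, and CH2Cl2 with excess MgBr2 keeps the little ether brought in with the Grignard solution from breaking the chelate. At −78 °C enolisation of the α-alkoxy aldehyde and β-elimination of silanolate should be slow, and the dithiane C–H is not acidic enough to be touched.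

Step 9
Reactants: 12 C5' methyl carbinol
Product: 13 dithiane with O3'-TBDPS and 4',5'-O-(4-methoxybenzylidene) acetal
Conditions: DDQ (1.2 equiv), 4 Å molecular sieves, CH2Cl2, 0 °C
Reagents that add atoms: none
Why: Oxidative acetal formation; DDQ abstracts hydride from the PMB methylene and, with no water present, the neighbouring O5' hydroxyl traps the oxocarbenium ion as a five-membered arylidene acetal. O4' and O5' are tied together without a new reagent and O3' remains the only silyl ether.

Step 10
Reactants: 13 dithiane acetal
Product: 14 C1' aldehyde (O3'-TBDPS, 4',5'-arylidene acetal)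
Conditions: MeI, CaCO3, MeCN/H2O (9:1), 45 °C
Reagents that add atoms: water, O
Why: Alkylative dithiane hydrolysis; S-methylation makes a sulfonium leaving group and water opens the thionium ion, while CaCO3 keeps the medium neutral so that the acetal and the silyl ether survive. The β-silyloxy aldehyde is used directly.

Step 11
Reactants: 15 2-nitroethanol
Product: 16 tert-butyl(dimethyl)(2-nitroethoxy)silane
Conditions: TBSCl, imidazole, CH2Cl2, 0 °C → rt
Reagents that add atoms: tert-butyl(chloro)dimethylsilane, CC(C)(C)[Si](C)(C)Cl
Why: Imidazole-mediated silylation of the primary alcohol; the silyl ether prevents loss of water to nitroethylene and gives a primary oxygen that can be freed selectively in step 16.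

Step 12
Reactants: 14 C1' aldehyde; 16 tert-butyl(dimethyl)(2-nitroethoxy)silane
Product: 17 nitro alcohol (C1' R carbinol, nitro carbon as epimers)
Conditions: Cu(OAc)2·H2O (10 mol%), 2,2'-(propane-2,2-diyl)bis(3a,8a-dihydro-8H-indeno[1,2-d]oxazole) (11 mol%, Si-face-selective enantiomer), EtOH, 0 °C → rt
Reagents that add atoms: none
Why: Henry (nitroaldol) reaction; acetate on divalent copper deprotonates 16, and nitronate and aldehyde meet on the chiral copper–bis(oxazoline) complex, which forms the bond from the future C4 of ring A to C1'. C1' is set by the catalyst (Si-face attack gives the R carbinol, 1,3-syn to O3'); the nitro-bearing carbon forms as epimers, which does not matter because it becomes sp2.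

Step 13
Reactants: 17 nitro alcohol
Product: 18 amino alcohol
Conditions: NiCl2·6H2O (0.3 equiv), NaBH4, MeOH, 0 °C
Reagents that add atoms: none
Why: Nickel boride generated in the flask from NiCl2 and NaBH4 reduces the aliphatic nitro group to the primary amine quickly at 0 °C, before retro-nitroaldol can erode C1'; silyl ethers and the acetal are inert.

Step 14
Reactants: 18 amino alcohol; 19 2-(1,3-oxazol-5-yl)acetic acid
Product: 20 hydroxy amide
Conditions: EDC·HCl, HOBt, CH2Cl2, 0 °C → rt
Reagents that add atoms: none
Why: Carbodiimide amide coupling through the HOBt ester; the primary amine is far more nucleophilic than the hindered C1' hydroxyl, so only N-acylation is expected.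

Step 15
Reactants: 20 hydroxy amide
Product: 21 O1'-THP amide
Conditions: 3,4-dihydro-2H-pyran, PPTS (cat.), CH2Cl2, rt
Reagents that add atoms: 3,4-dihydro-2H-pyran, C1CCOC=C1
Why: Acid-catalysed addition of the C1' hydroxyl to the enol ether (tetrahydropyranylation). The THP ether resists fluoride and base, so it stays on through steps 16–20 and leaves together with the arylidene acetal in step 21, where its extra acetal centre disappears.

Step 16
Reactants: 21 O1'-THP amide
Product: 22 O1'-THP amide primary alcohol
Conditions: HF·pyridine, pyridine, THF, 0 °C → rt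
Reagents that add atoms: none
Why: Fluoride cleavage of the primary TBS ether; the hindered secondary TBDPS ether reacts far more slowly, and the pyridine buffer protects the THP ether and the arylidene acetal.

Step 17
Reactants: 22 primary alcohol
Product: 23 α-amido aldehyde
Conditions: Dess–Martin periodinane, NaHCO3, CH2Cl2, 0 °C → rt
Reagents that add atoms: none
Why: Dess–Martin oxidation of the primary alcohol under buffered, non-basic conditions; the aldehyde is used crude because its α-centre is labile, which is harmless as that carbon becomes C4 of ring A.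

Step 18
Reactants: 23 α-amido aldehyde
Product: 25 protected bis-oxazole (O1'-THP, O3'-TBDPS, 4',5'-arylidene acetal), via 5-bromo-4,5-dihydro-oxazole 24 (not isolated)
Conditions: PPh3, BrCl2CCCl2Br, 2,6-di-tert-butyl-4-methylpyridine, CH2Cl2, 0 °C → rt; then DBU, MeCN, rt
Reagents that add atoms: none
Why: Robinson–Gabriel-type cyclodehydration of an α-amido aldehyde; the amide oxygen adds to the aldehyde carbon (5-exo-trig, O1–C5 bond of ring A), the bromophosphonium salt formed from PPh3 and BrCl2CCCl2Br turns the hemiaminal hydroxyl into bromide, and DBU removes HBr to aromatise. The hindered pyridine takes up HBr so that the THP ether and the acetal do not meet acid.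

Step 19
Reactants: 25 protected bis-oxazole
Product: 26 C3' alcohol
Conditions: TBAF, THF, 0 °C → rt
Reagents that add atoms: none
Why: Fluoride-mediated desilylation of the single remaining silyl ether frees O3' alone; the THP ether, the arylidene acetal and both oxazoles are inert to TBAF.

Step 20
Reactants: 26 C3' alcohol; 27 tetradecanoyl chloride
Product: 28 O3' tetradecanoate (O1'-THP, 4',5'-arylidene acetal)
Conditions: pyridine, DMAP (cat.), CH2Cl2, 0 °C → rt
Reagents that add atoms: none
Why: DMAP-catalysed acylation of the only free hydroxyl with the acid chloride; no other nucleophilic site competes, so the ester can only form on O3'.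

Step 21
Reactants: 28 O3' tetradecanoate
Product: 29 CNP0187414.1, (2S,3R,4S,6R)-2,3,6-trihydroxy-6-[2-(1,3-oxazol-5-ylmethyl)-1,3-oxazol-4-yl]hexan-4-yl tetradecanoate
Conditions: AcOH/THF/H2O (3:1:1), 35–40 °C
Reagents that add atoms: none
Why: Mild aqueous acid hydrolyses the THP mixed acetal and the arylidene acetal in one operation and releases O1', O4' and O5'. Dilute acetic acid at modest temperature is chosen because the ester can shift to O4' under base or strong acid; the oxazoles and the ester itself are stable.

## Compound list

1 | 2-deoxy-D-ribose (open-chain form drawn) | O=CC[C@H](O)[C@H](O)CO | starting material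
2 | propane-1,3-dithiol | SCCCS | starting material
3 | (2R,3S)-4-(1,3-dithian-2-yl)butane-1,2,3-triol | O[C@@H](CC1SCCCS1)[C@H](O)CO | intermediate
4 | (1S)-2-(1,3-dithian-2-yl)-1-[(4R)-2,2-dimethyl-1,3-dioxolan-4-yl]ethan-1-ol | O[C@@H](CC1SCCCS1)[C@H]1COC(C)(C)O1 | intermediate
5 | tert-butyl{(1S)-2-(1,3-dithian-2-yl)-1-[(4R)-2,2-dimethyl-1,3-dioxolan-4-yl]ethoxy}diphenylsilane | CC(C)(C)[Si](c1ccccc1)(c1ccccc1)O[C@@H](CC1SCCCS1)[C@H]1COC(C)(C)O1 | intermediate
6 | (2R,3S)-3-{[tert-butyl(diphenyl)silyl]oxy}-4-(1,3-dithian-2-yl)butane-1,2-diol | CC(C)(C)[Si](c1ccccc1)(c1ccccc1)O[C@@H](CC1SCCCS1)[C@H](O)CO | intermediate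
7 | 4-methoxybenzaldehyde dimethyl acetal | COC(OC)c1ccc(OC)cc1 | starting material
8 | tert-butyl{(1S)-2-(1,3-dithian-2-yl)-1-[(4R)-2-(4-methoxyphenyl)-1,3-dioxolan-4-yl]ethoxy}diphenylsilane (both epimers at the acetal carbon) | CC(C)(C)[Si](c1ccccc1)(c1ccccc1)O[C@@H](CC1SCCCS1)[C@H]1COC(c2ccc(OC)cc2)O1 | intermediate
9 | (2R,3S)-3-{[tert-butyl(diphenyl)silyl]oxy}-4-(1,3-dithian-2-yl)-2-[(4-methoxyphenyl)methoxy]butan-1-ol | CC(C)(C)[Si](c1ccccc1)(c1ccccc1)O[C@@H](CC1SCCCS1)[C@H](OCc1ccc(OC)cc1)CO | intermediate
10 | (2S,3S)-3-{[tert-butyl(diphenyl)silyl]oxy}-4-(1,3-dithian-2-yl)-2-[(4-methoxyphenyl)methoxy]butanal | CC(C)(C)[Si](c1ccccc1)(c1ccccc1)O[C@@H](CC1SCCCS1)[C@H](OCc1ccc(OC)cc1)C=O | intermediate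
11 | methylmagnesium bromide | C[Mg]Br | starting material
12 | (2S,3R,4S)-4-{[tert-butyl(diphenyl)silyl]oxy}-5-(1,3-dithian-2-yl)-3-[(4-methoxyphenyl)methoxy]pentan-2-ol | CC(C)(C)[Si](c1ccccc1)(c1ccccc1)O[C@@H](CC1SCCCS1)[C@H](OCc1ccc(OC)cc1)[C@H](C)O | intermediate
13 | tert-butyl{(1S)-2-(1,3-dithian-2-yl)-1-[(4R,5S)-2-(4-methoxyphenyl)-5-methyl-1,3-dioxolan-4-yl]ethoxy}diphenylsilane (both epimers at the acetal carbon) | CC(C)(C)[Si](c1ccccc1)(c1ccccc1)O[C@@H](CC1SCCCS1)[C@H](O2)[C@H](C)OC2c1ccc(OC)cc1 | intermediate
14 | (3S)-3-{[tert-butyl(diphenyl)silyl]oxy}-3-[(4R,5S)-2-(4-methoxyphenyl)-5-methyl-1,3-dioxolan-4-yl]propanal (acetal epimers) | CC(C)(C)[Si](c1ccccc1)(c1ccccc1)O[C@@H](CC=O)[C@H](O2)[C@H](C)OC2c1ccc(OC)cc1 | intermediate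
15 | 2-nitroethanol | OCC[N+](=O)[O-] | starting material
16 | tert-butyl(dimethyl)(2-nitroethoxy)silane | CC(C)(C)[Si](C)(C)OCC[N+](=O)[O-] | intermediate
17 | (3R,5S)-1-{[tert-butyl(dimethyl)silyl]oxy}-5-{[tert-butyl(diphenyl)silyl]oxy}-5-[(4R,5S)-2-(4-methoxyphenyl)-5-methyl-1,3-dioxolan-4-yl]-2-nitropentan-3-ol (epimers at C2 and at the acetal carbon) | CC(C)(C)[Si](C)(C)OCC([N+](=O)[O-])[C@H](O)C[C@H](O[Si](c1ccccc1)(c1ccccc1)C(C)(C)C)[C@H](O2)[C@H](C)OC2c1ccc(OC)cc1 | intermediate
18 | (3R,5S)-2-amino-1-{[tert-butyl(dimethyl)silyl]oxy}-5-{[tert-butyl(diphenyl)silyl]oxy}-5-[(4R,5S)-2-(4-methoxyphenyl)-5-methyl-1,3-dioxolan-4-yl]pentan-3-ol (epimers at C2 and at the acetal carbon) | CC(C)(C)[Si](C)(C)OCC(N)[C@H](O)C[C@H](O[Si](c1ccccc1)(c1ccccc1)C(C)(C)C)[C@H](O2)[C@H](C)OC2c1ccc(OC)cc1 | intermediate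
19 | 2-(1,3-oxazol-5-yl)acetic acid | OC(=O)Cc1cnco1 | starting material
20 | N-[(3R,5S)-1-{[tert-butyl(dimethyl)silyl]oxy}-5-{[tert-butyl(diphenyl)silyl]oxy}-3-hydroxy-5-[(4R,5S)-2-(4-methoxyphenyl)-5-methyl-1,3-dioxolan-4-yl]pentan-2-yl]-2-(1,3-oxazol-5-yl)acetamide (epimers at C2 and at the acetal carbon) | CC(C)(C)[Si](C)(C)OCC(NC(=O)Cc1cnco1)[C@H](O)C[C@H](O[Si](c1ccccc1)(c1ccccc1)C(C)(C)C)[C@H](O2)[C@H](C)OC2c1ccc(OC)cc1 | intermediate
21 | N-[(3R,5S)-1-{[tert-butyl(dimethyl)silyl]oxy}-5-{[tert-butyl(diphenyl)silyl]oxy}-5-[(4R,5S)-2-(4-methoxyphenyl)-5-methyl-1,3-dioxolan-4-yl]-3-(oxan-2-yloxy)pentan-2-yl]-2-(1,3-oxazol-5-yl)acetamide (epimers at C2 and at both acetal carbons) | CC(C)(C)[Si](C)(C)OCC(NC(=O)Cc1cnco1)[C@H](OC1CCCCO1)C[C@H](O[Si](c1ccccc1)(c1ccccc1)C(C)(C)C)[C@H](O2)[C@H](C)OC2c1ccc(OC)cc1 | intermediate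
22 | N-[(3R,5S)-5-{[tert-butyl(diphenyl)silyl]oxy}-1-hydroxy-5-[(4R,5S)-2-(4-methoxyphenyl)-5-methyl-1,3-dioxolan-4-yl]-3-(oxan-2-yloxy)pentan-2-yl]-2-(1,3-oxazol-5-yl)acetamide (epimers at C2 and at both acetal carbons) | OCC(NC(=O)Cc1cnco1)[C@H](OC1CCCCO1)C[C@H](O[Si](c1ccccc1)(c1ccccc1)C(C)(C)C)[C@H](O2)[C@H](C)OC2c1ccc(OC)cc1 | intermediate
23 | N-[(3R,5S)-5-{[tert-butyl(diphenyl)silyl]oxy}-5-[(4R,5S)-2-(4-methoxyphenyl)-5-methyl-1,3-dioxolan-4-yl]-3-(oxan-2-yloxy)-1-oxopentan-2-yl]-2-(1,3-oxazol-5-yl)acetamide (epimers at C2 and at both acetal carbons) | O=CC(NC(=O)Cc1cnco1)[C@H](OC1CCCCO1)C[C@H](O[Si](c1ccccc1)(c1ccccc1)C(C)(C)C)[C@H](O2)[C@H](C)OC2c1ccc(OC)cc1 | intermediate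
24 | 5-bromo-4-[(1R,3S)-3-{[tert-butyl(diphenyl)silyl]oxy}-3-[(4R,5S)-2-(4-methoxyphenyl)-5-methyl-1,3-dioxolan-4-yl]-1-(oxan-2-yloxy)propyl]-2-(1,3-oxazol-5-ylmethyl)-4,5-dihydro-1,3-oxazole (epimers at ring C4, C5 and both acetal carbons) | BrC1OC(Cc2cnco2)=NC1[C@H](OC1CCCCO1)C[C@H](O[Si](c1ccccc1)(c1ccccc1)C(C)(C)C)[C@H](O2)[C@H](C)OC2c1ccc(OC)cc1 | intermediate (not isolated)
25 | 4-[(1R,3S)-3-{[tert-butyl(diphenyl)silyl]oxy}-3-[(4R,5S)-2-(4-methoxyphenyl)-5-methyl-1,3-dioxolan-4-yl]-1-(oxan-2-yloxy)propyl]-2-(1,3-oxazol-5-ylmethyl)-1,3-oxazole (epimers at both acetal carbons) | CC(C)(C)[Si](c1ccccc1)(c1ccccc1)O[C@@H](C[C@@H](OC1CCCCO1)c1coc(Cc2cnco2)n1)[C@H](O2)[C@H](C)OC2c1ccc(OC)cc1 | intermediate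
26 | (1S,3R)-1-[(4S,5S)-2-(4-methoxyphenyl)-5-methyl-1,3-dioxolan-4-yl]-3-(oxan-2-yloxy)-3-[2-(1,3-oxazol-5-ylmethyl)-1,3-oxazol-4-yl]propan-1-ol (epimers at both acetal carbons; the 4S descriptor reflects a CIP priority change, not a change of geometry) | O[C@@H](C[C@@H](OC1CCCCO1)c1coc(Cc2cnco2)n1)[C@H](O2)[C@H](C)OC2c1ccc(OC)cc1 | intermediate
27 | tetradecanoyl chloride | CCCCCCCCCCCCCC(Cl)=O | starting material
28 | (1S,3R)-1-[(4R,5S)-2-(4-methoxyphenyl)-5-methyl-1,3-dioxolan-4-yl]-3-(oxan-2-yloxy)-3-[2-(1,3-oxazol-5-ylmethyl)-1,3-oxazol-4-yl]propyl tetradecanoate (epimers at both acetal carbons) | CCCCCCCCCCCCCC(=O)O[C@@H](C[C@@H](OC1CCCCO1)c1coc(Cc2cnco2)n1)[C@H](O2)[C@H](C)OC2c1ccc(OC)cc1 | intermediate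
29 | (2S,3R,4S,6R)-2,3,6-trihydroxy-6-[2-(1,3-oxazol-5-ylmethyl)-1,3-oxazol-4-yl]hexan-4-yl tetradecanoate (CNP0187414.1) | CCCCCCCCCCCCCC(=O)O[C@@H](C[C@@H](O)c1coc(Cc2cnco2)n1)[C@H](O)[C@H](C)O | target

## Step count and least certain steps

Total: 21 steps. Longest linear sequence: 20 steps (steps 1–10, then 12–21, from 1); step 11 is a one-step branch from 15.

**Step 8 (key step).** The most likely failure is loss of chelation control. Ether brought in with the Grignard reagent competes for magnesium, the open Felkin–Anh pathway then delivers methyl to the other face, and C5' forms with poor facial selectivity; enolisation of the α-alkoxy aldehyde could also erode C4'. The fallback sets out from 12, taken as the mixture of C5' epimers. Parikh–Doering oxidation should give the methyl ketone (3S,4S)-4-{[tert-butyl(diphenyl)silyl]oxy}-5-(1,3-dithian-2-yl)-3-[(4-methoxyphenyl)methoxy]pentan-2-one F1. Reduction with the bulky, non-chelating hydride K[s-Bu3BH] in THF at −78 °C should then follow the polar Felkin–Anh model, which for a ketone leads to the syn alcohol. The stereocentre is then set by hydride delivery instead of carbanion delivery, and the sequence comes back at 12.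

**Step 12.** The most likely failure is poor facial selectivity at C1'. The catalyst acts on an α-unbranched aldehyde whose only stereocentre is remote, the substituted nitroalkane reacts slowly, and retro-nitroaldol equilibration can wear down whatever selectivity is reached. The fallback sets out from 14 and replaces catalyst control by an auxiliary.
- The boron enolate of (4S)-4-benzyl-3-(chloroacetyl)-1,3-oxazolidin-2-one (Bu2BOTf, Et3N, −78 °C) should add through a Zimmerman–Traxler chair (Evans aldol) in the sense required at C1'. This gives the syn chlorohydrin (4S)-4-benzyl-3-[(2S,3R,5S)-5-{[tert-butyl(diphenyl)silyl]oxy}-2-chloro-3-hydroxy-5-[(4R,5S)-2-(4-methoxyphenyl)-5-methyl-1,3-dioxolan-4-yl]pentanoyl]-1,3-oxazolidin-2-one F2.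
- NaN3 in DMF displaces chloride with inversion to give the azide (4S)-3-[(2R,3R,5S)-2-azido-5-{[tert-butyl(diphenyl)silyl]oxy}-3-hydroxy-5-[(4R,5S)-2-(4-methoxyphenyl)-5-methyl-1,3-dioxolan-4-yl]pentanoyl]-4-benzyl-1,3-oxazolidin-2-one F3.
- 3,4-Dihydro-2H-pyran with PPTS gives its THP ether (4S)-3-[(2R,3R,5S)-2-azido-5-{[tert-butyl(diphenyl)silyl]oxy}-5-[(4R,5S)-2-(4-methoxyphenyl)-5-methyl-1,3-dioxolan-4-yl]-3-(oxan-2-yloxy)pentanoyl]-4-benzyl-1,3-oxazolidin-2-one F4.
- LiAlH4 in THF at 0 °C reduces the azide and cleaves the imide to the amino alcohol (2S,3R,5S)-2-amino-5-{[tert-butyl(diphenyl)silyl]oxy}-5-[(4R,5S)-2-(4-methoxyphenyl)-5-methyl-1,3-dioxolan-4-yl]-3-(oxan-2-yloxy)pentan-1-ol F5.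
- Coupling of F5 with 19 (EDC·HCl, HOBt) acylates nitrogen only and comes back at 22, as a single epimer at the nitrogen-bearing carbon.

These five operations replace steps 11–16.

**Step 18.** The most likely failure is β-elimination of the C1' alkoxy group from the enolisable α-amido aldehyde before the ring closes, or incomplete closure, because an aldehyde with a leaving group two atoms away is exposed to amine bases. The fallback sets out from 22 and avoids the aldehyde. Bis(2-methoxyethyl)aminosulfur trifluoride (CH2Cl2, −20 °C) should cyclodehydrate the serine-type hydroxy amide directly to the oxazoline 4-[(1R,3S)-3-{[tert-butyl(diphenyl)silyl]oxy}-3-[(4R,5S)-2-(4-methoxyphenyl)-5-methyl-1,3-dioxolan-4-yl]-1-(oxan-2-yloxy)propyl]-2-(1,3-oxazol-5-ylmethyl)-4,5-dihydro-1,3-oxazole F6. Dehydrogenation with NiO2 in benzene at reflux then comes back at 25. This oxidation is known for 4-alkyl oxazolines but is less efficient than for 4-carboxylates, so it is a reserve only.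

**Step 9.** The most likely failure is competing attack of DDQ on the dithiane (oxidation at sulfur or hydride abstraction at C1'), with loss of the C1' protecting group, because thioacetals are themselves cleaved by this oxidant under forcing conditions. The fallback sets out from 12 and uses no oxidant. MgBr2·OEt2 with Me2S in CH2Cl2 at rt removes the PMB ether as a sulfonium salt and gives the diol (2S,3R,4S)-4-{[tert-butyl(diphenyl)silyl]oxy}-5-(1,3-dithian-2-yl)pentane-2,3-diol F7. Transacetalisation of F7 with 7 (PPTS, CH2Cl2) then comes back at 13, two operations in place of one.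

## Further compounds

F1 | step 8 | (3S,4S)-4-{[tert-butyl(diphenyl)silyl]oxy}-5-(1,3-dithian-2-yl)-3-[(4-methoxyphenyl)methoxy]pentan-2-one | CC(C)(C)[Si](c1ccccc1)(c1ccccc1)O[C@@H](CC1SCCCS1)[C@H](OCc1ccc(OC)cc1)C(C)=O
F2 | step 12 | (4S)-4-benzyl-3-[(2S,3R,5S)-5-{[tert-butyl(diphenyl)silyl]oxy}-2-chloro-3-hydroxy-5-[(4R,5S)-2-(4-methoxyphenyl)-5-methyl-1,3-dioxolan-4-yl]pentanoyl]-1,3-oxazolidin-2-one | O=C1OC[C@H](Cc2ccccc2)N1C(=O)[C@@H](Cl)[C@H](O)C[C@H](O[Si](c1ccccc1)(c1ccccc1)C(C)(C)C)[C@H](O2)[C@H](C)OC2c1ccc(OC)cc1
F3 | step 12 | (4S)-3-[(2R,3R,5S)-2-azido-5-{[tert-butyl(diphenyl)silyl]oxy}-3-hydroxy-5-[(4R,5S)-2-(4-methoxyphenyl)-5-methyl-1,3-dioxolan-4-yl]pentanoyl]-4-benzyl-1,3-oxazolidin-2-one | O=C1OC[C@H](Cc2ccccc2)N1C(=O)[C@H](N=[N+]=[N-])[C@H](O)C[C@H](O[Si](c1ccccc1)(c1ccccc1)C(C)(C)C)[C@H](O2)[C@H](C)OC2c1ccc(OC)cc1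
F4 | step 12 | (4S)-3-[(2R,3R,5S)-2-azido-5-{[tert-butyl(diphenyl)silyl]oxy}-5-[(4R,5S)-2-(4-methoxyphenyl)-5-methyl-1,3-dioxolan-4-yl]-3-(oxan-2-yloxy)pentanoyl]-4-benzyl-1,3-oxazolidin-2-one | O=C1OC[C@H](Cc2ccccc2)N1C(=O)[C@H](N=[N+]=[N-])[C@H](OC1CCCCO1)C[C@H](O[Si](c1ccccc1)(c1ccccc1)C(C)(C)C)[C@H](O2)[C@H](C)OC2c1ccc(OC)cc1
F5 | step 12 | (2S,3R,5S)-2-amino-5-{[tert-butyl(diphenyl)silyl]oxy}-5-[(4R,5S)-2-(4-methoxyphenyl)-5-methyl-1,3-dioxolan-4-yl]-3-(oxan-2-yloxy)pentan-1-ol | OC[C@H](N)[C@H](OC1CCCCO1)C[C@H](O[Si](c1ccccc1)(c1ccccc1)C(C)(C)C)[C@H](O2)[C@H](C)OC2c1ccc(OC)cc1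
F6 | step 18 | 4-[(1R,3S)-3-{[tert-butyl(diphenyl)silyl]oxy}-3-[(4R,5S)-2-(4-methoxyphenyl)-5-methyl-1,3-dioxolan-4-yl]-1-(oxan-2-yloxy)propyl]-2-(1,3-oxazol-5-ylmethyl)-4,5-dihydro-1,3-oxazole | C1OC(Cc2cnco2)=NC1[C@H](OC1CCCCO1)C[C@H](O[Si](c1ccccc1)(c1ccccc1)C(C)(C)C)[C@H](O2)[C@H](C)OC2c1ccc(OC)cc1
F7 | step 9 | (2S,3R,4S)-4-{[tert-butyl(diphenyl)silyl]oxy}-5-(1,3-dithian-2-yl)pentane-2,3-diol | CC(C)(C)[Si](c1ccccc1)(c1ccccc1)O[C@@H](CC1SCCCS1)[C@H](O)[C@H](C)O
A1 | alternative 1 | 4-[(1R,3S)-1-{[tert-butyl(dimethyl)silyl]oxy}-3-[(4-methoxyphenyl)methoxy]-3-[(4R,5S)-2,2,5-trimethyl-1,3-dioxolan-4-yl]propyl]-2-(1,3-oxazol-5-ylmethyl)-1,3-oxazole | COc1ccc(CO[C@@H](C[C@@H](O[Si](C)(C)C(C)(C)C)c2coc(Cc3cnco3)n2)[C@H](O4)[C@H](C)OC4(C)C)cc1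
A2 | alternative 1 | N-[(3R,5S)-3-{[tert-butyl(dimethyl)silyl]oxy}-1-hydroxy-5-[(4-methoxyphenyl)methoxy]-5-[(4R,5S)-2,2,5-trimethyl-1,3-dioxolan-4-yl]pentan-2-yl]-2-(1,3-oxazol-5-yl)acetamide (epimers at C2) | COc1ccc(CO[C@@H](C[C@@H](O[Si](C)(C)C(C)(C)C)C(CO)NC(=O)Cc2cnco2)[C@H](O3)[C@H](C)OC3(C)C)cc1
A3 | alternative 2 | (2S,3R,4S,6R)-3,6-bis{[tert-butyl(dimethyl)silyl]oxy}-2-hydroxy-6-[2-(1,3-oxazol-5-ylmethyl)-1,3-oxazol-4-yl]hexan-4-yl tetradecanoate | CCCCCCCCCCCCCC(=O)O[C@@H](C[C@@H](O[Si](C)(C)C(C)(C)C)c1coc(Cc2cnco2)n1)[C@H](O[Si](C)(C)C(C)(C)C)[C@H](C)O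
A4 | alternative 2 | (3S,4S,6R)-3,6-bis{[tert-butyl(dimethyl)silyl]oxy}-4-hydroxy-6-[2-(1,3-oxazol-5-ylmethyl)-1,3-oxazol-4-yl]hexan-2-one | O[C@@H](C[C@@H](O[Si](C)(C)C(C)(C)C)c1coc(Cc2cnco2)n1)[C@H](O[Si](C)(C)C(C)(C)C)C(C)=O
A5 | alternative 2 | tetradecanal | CCCCCCCCCCCCCC=O
A6 | alternative 3 | (3R,5S)-1-{[tert-butyl(dimethyl)silyl]oxy}-5-[(4-methoxyphenyl)methoxy]-2-nitro-5-[(4R,5S)-2,2,5-trimethyl-1,3-dioxolan-4-yl]pentan-3-ol (epimers at C2) | [O-][N+](=O)C(CO[Si](C)(C)C(C)(C)C)[C@H](O)C[C@H](OCc1ccc(OC)cc1)[C@H](O3)[C@H](C)OC3(C)C
A7 | alternative 3 | (3S)-3-[(4-methoxyphenyl)methoxy]-3-[(4R,5S)-2,2,5-trimethyl-1,3-dioxolan-4-yl]propanal | O=CC[C@H](OCc1ccc(OC)cc1)[C@H](O2)[C@H](C)OC2(C)C
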